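At the last readings the alder run holds 50.3% of its substrate after 3.00 min, and the elm run holds 46.3% after 60.0 s. We must choose the temperature of the next run, spring or dawn, with the same charge and time, and the choice hangs on how much free substrate that time leaves.

| flask | substrate | reagent | temperature | remark | time |
|---|---|---|---|---|---|
| alder | 1 M | 0.65 M | 116 °C | run made earlier |  |
| elm | 1 M | 2.6 M | 130 °C | run made earlier |  |
| spring | 1.0 M | 1.30 M | 110 °C |  | 5.0 min |
| dawn | 1.0 M | 1.30 M | 135 °C |  | 5.0 min |

alder run (percent of the substrate charged)

| time / min | substrate / % | side product / % | intermediate / % | target / % |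
|---|---|---|---|---|
| 0.200 | 90.8 | 0.1 | 5.1 | 0.3 |
| 0.667 | 79.8 | 0.8 | 6.6 | 2.5 |
| 1.00 | 74.2 | 2.1 | 5.9 | 4.5 |
| 1.50 | 67.2 | 2.4 | 4.9 | 5.8 |
| 2.50 | 55.2 | 3.8 | 3.3 | 8.4 |
| 3.00 | 50.3 | 4.0 | 2.4 | 9.5 |

elm run (percent of the substrate charged)

| time / s | substrate / % | side product / % | intermediate / % | target / % |
|---|---|---|---|---|
| 10.0 | 83.0 | 0 | 4.5 | 3.5 |
| 15.0 | 78.0 | 0.8 | 3.8 | 5.9 |
| 20.0 | 73.8 | 1.0 | 3.1 | 7.6 |
| 40.0 | 58.0 | 2.1 | 1.8 | 12.1 |
| 60.0 | 46.3 | 2.3 | 1.2 | 14.7 |

(readings scatter by 0.3 percentage points)

- which of these there is most of at the end, counted by the substrate in it, spring (target / intermediate / side product / substrate)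
- which of these there is most of at the end, counted by the substrate in it, dawn (target / intermediate / side product / substrate)
- final amount of the leader among these, as a percentage of the substrate charged, in spring
- final amount of the leader among these, as a percentage of the substrate charged, in dawn

We replace each curve by its mean. Alder gives 0.229 min⁻¹, and this is the mean decay constant: the natural logarithm of the fraction of substrate left, sign reversed, divided by the time, an apparent first-order constant. Elm gives 0.770 min⁻¹. We set aside that the reagent differs and draw a straight line through the logarithm of the constant against temperature, which gives 0.136 min⁻¹ for spring and 1.19 min⁻¹ for dawn. But the mean has an error: at 1.00 min the alder constant gives 79.5% against a reading of 74.2%, so in alder it runs 5.3 percentage points high at that time.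

By our reckoning spring keeps 50.6% of its substrate and dawn 0.264%. By this reckoning dawn turns over more of the substrate in the same time, so we would run dawn.

The forecast puts substrate in the lead in spring at 33% (range 26% to 42%) and target in the lead in dawn at 27% (range 18% to 40%), where “substrate is nearly gone”. Its spring figure lies below our 50.6%.

The flasks give substrate leading spring at 44.6% and target leading dawn at 14.8%, so spring ends with more target, 18.9%, than dawn.

    substrate ⇌ dormant form (K = 31.0, k = 0.0969 min⁻¹, Ea = 110 kJ mol⁻¹, ΔH = −56.0 kJ mol⁻¹)
    intermediate → side product (k = 0.164 min⁻¹, Ea = 102 kJ mol⁻¹)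
    substrate ⇌ intermediate + leaving ligand (K = 0.0130 M, k = 0.242 min⁻¹, Ea = 98.0 kJ mol⁻¹, ΔH = −52.0 kJ mol⁻¹)
    reagent + intermediate → target (k = 0.830 M⁻¹ min⁻¹, Ea = 65.0 kJ mol⁻¹)
    (constants at 110 °C)

Dawn still holds 6.92% substrate, so its mean decay constant is 0.534 min⁻¹, below our 1.19 min⁻¹. The difference in temperature is the main reason for the gap in free substrate between dawn and spring: without it dawn ends at 44.6% instead of 6.92%. A part of the reason why the constant of dawn lies below ours is the falling back of intermediate and leaving ligand to substrate: without that return, dawn ends at 0.855% instead of 6.92%. For the neighbour flask, spring run at 125 °C, the carried constant gives 0.499 min⁻¹ and so 8.23% substrate; the computed flask holds 13.2%.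

(All runs stem from a simulated flask from invented constants.)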